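## The problem

Compound 21 is 7,9-ditigloyloxylongipin-2-en-1-one, (4R,5S,7R,9R,10R,11R). The numbering used for all compounds is C1(=O)–C2H=C3(CH3)–C4H–C5H–C6(CH3)2–C7H(O)–C8H2–C9H(O)–C10(CH3)–C11H, with the further bonds C4–C10, C5–C11 and C11–C1.

- **Ring system.** The core is one cyclobutane (C4, C5, C11, C10) bridged across both diagonals. C4/C11 are bridged by the enone C3=C2–C1, giving a bicyclo[3.1.1]heptenone. C5/C10 are bridged by C6–C7–C8–C9, giving a bicyclo[4.1.1]octane.
- **Closure problem.** Every six- and seven-membered ring holds two adjacent cyclobutane bonds. No [2+2] closure can therefore start from a preformed ring, and any single-bond closure must make a strained ring next to quaternary C6 or C10.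
- **Locked centres.** The double bridge locks the four cyclobutane stereocentres to each other. Without the enone and the esters the skeleton would have a mirror plane through C5, C10 and the C6–C9 bridge.
- **Real stereochemical task.** The sense of the enone (C1 on C11, C3 on C4) must be tied to the anti-diol (C9–O on the C11 side, C7–O on the C4 side). The core gives a reagent at C7 or C9 almost no facial bias, so this link has to be made locally, C9 against C10.
- **Sensitive groups.** The strained, photolabile and acid-sensitive vinylcyclobutane enone and two hindered tiglates (sensitive to base, hydride and nucleophiles) call for a mild end game.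
- **Enabling feature.** Carbonyl carbon C1 is bonded to C11, and C11 carries the cyclobutane bond C10–C11. Shifting C10 back from C11 to C1 (a retro-semipinacol move) turns ring C1–C2=C3–C4–C5–C11 into the cyclohexene of a bicyclo[2.2.1]heptene with C10 as its one-carbon bridge. That is the Diels–Alder adduct of a cyclopentadiene (C1–C4 plus C10) and an alkene C5=C11, and the chain C6–C9 already tethers that alkene to C10.

## Retrosynthesis

**21 to 19 (cut C10–C11, remake C10–C1).**
- The other cyclobutane bonds are poorer cuts. C5–C11 and C4–C5 would need substitution at neopentyl C5, and C4–C10 has no heteroatom handle nearby.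
- Moving C5 instead of C10 back to C1 would give a cyclopentadiene with hydrogen on its sp3 carbon, which scrambles by 1,5-hydrogen shifts.
- Moving C10 gives amine 19, a less strained norbornene. Its C1 silyl ether becomes the ketone and its C2=C3 bond becomes the enone alkene, so no extra oxygen or redox step is needed.
- The forward shift needs a leaving group on the endo face of C11, anti to C1–C10, and migration of C10 rather than of vinyl C2.

**18 to 16 through 17 (cut C4–C5 and C1–C11).**
- Nitro adduct 18, the precursor of 19, is the intramolecular Diels–Alder adduct of silyloxydiene 17, which is the γ-dienol ether of monocyclic enone 16.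
- Two rings and four stereocentres vanish in one cut, and what remains is a cyclopentenone with a side chain.
- A nitro group on C11 is chosen because it polarises the dienophile in the required sense (C5 to C4, C11 to C1) and later becomes the leaving group.
- The forward reaction needs regiocontrol only. Face and endo/exo sense are fixed by the tether and the E geometry.

**16 to 15 to 13 + 14 (cut C11–N and the two ester C–O bonds).**
- The nitroalkene comes from the terminal vinyl group of 15 by radical nitration, so C11 is present from the first step.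
- The tiglates are put on diol 13 with 14 before the key step. Because C10 is quaternary they cannot eliminate, and they replace any further protecting group.

**13/12 to 10 (cut C10–CH3).**
- The C10/C9 relation encodes the link between enone sense and diol.
- It is set next to an existing stereocentre by methylating the chelated dianion 11 of aldol 10. Both C10 epimers of 10 converge.

**10 to 6 + 9 (cut C9–C10).**
- An aldol joins the ring (9, from 7) to the chain aldehyde 6.
- The β-alkoxy group at C7 controls C9 in the 1,3-anti sense, which is the relation found in 21.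
- The neighbouring cut C8–C9 would need an α-quaternary β-keto aldehyde of defined configuration and gives no such control.

**6 to 5 to 4 to 1 + 2 (cut C6–C7).**
- Reverse prenylation of the three-carbon unit 1 with allene 2 makes quaternary C6, the C5=C11 vinyl group and the only catalyst-controlled stereocentre, C7, in one step.
- All other centres follow by relay: C7 to C9, C9 to C10, C10 to C1/C4/C5/C11.

## Roads not taken

**Alternative 1:** (the most obvious) cut C5–C11. In the forward key step the α′-enolate of the bicyclo[5.4.0]undecenone mesylate A1 displaces the C5 sulfonate. This is the classical closure of bridged cyclobutanes in this terpene family.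
- C5 is secondary and neopentyl (next to C6), so backside attack is slow and elimination or γ-deprotonation of the enone can compete.
- A1 already holds five stereocentres on a 6–7 ring system that needs its own synthesis.
- Strong base forbids the esters.
- Nothing in A1 links the enone sense to the diol more easily than in 21.
- The chosen plan makes the hindered C4–C5 bond by cycloaddition and closes the four-membered ring by a shift, not a substitution.

**Alternative 2:** cut C4–C10 and C5–C11. In the forward key step the open-chain acid A2 is dehydrochlorinated through its chloride to a vinylketene, and an intramolecular [2+2] gives cyclobutanone A3.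
- The cycloaddition type is well known, but the ketene carbon C5 arrives as C=O. The C5–C6 bond to a quaternary carbon must be made afterwards, and this leaves a tertiary cyclobutanol to be deoxygenated.
- C1 needs a late allylic oxidation and the exocyclic alkene must be moved.
- The alkene face is controlled only by allylic C9. With alkyl anti and alkoxy inside, that centre should favour the wrong face for a 9R centre.
- The work after this key step outweighs its gain.

**Alternative 3:** keep the bicyclic enone from the chiral pool and cut C5–C6 and C8–C9. The route would start from (+)-verbenone A4, oxidise one C10 methyl group to aldehyde A5, and attach the C6–C8 unit to C5.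
- Two unactivated C–H bonds must be functionalised.
- The methyl group needed is the one that points away from the enone bridge and from any directing group.
- No known C–H functionalisation joins a cyclobutane CH2 to a quaternary carbon.
- The C9 configuration would again have to be set against a core that offers no bias.

Key step: step 10

Assumption: the antipode of SEGPHOS written in step 1 is taken to be the one that gives the 3R alcohol. If the sense of induction is the opposite, the other antipode is used and nothing else changes.

## Steps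

Step 1
Reactants: 1 3,3-diethoxypropan-1-ol; 2 3-methylbuta-1,2-diene
Product: 4 (3R)-1,1-diethoxy-4,4-dimethylhex-5-en-3-ol, via 3,3-diethoxypropanal 3 (not isolated)
Conditions: [Ir(cod)Cl]2 (2.5 mol%), (R)-SEGPHOS (5 mol%), 4-chloro-3-nitrobenzoic acid (10 mol%), allyl acetate (10 mol%), Cs2CO3 (20 mol%), toluene, 60–80 °C, sealed tube
Reagents that add atoms: none
Why: Iridium-catalysed transfer-hydrogenative carbonyl tert-prenylation: 1 is dehydrogenated to 3, the iridium hydride adds to 2, and the dimethylallyl-iridium species adds through its substituted terminus in a closed chair transition state. One operation makes C6–C7, quaternary C6, the vinyl group C5=C11 and, under ligand control, C7 (R).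

Step 2
Reactants: 4 (3R)-1,1-diethoxy-4,4-dimethylhex-5-en-3-ol
Product: 5 1-({[(3R)-1,1-diethoxy-4,4-dimethylhex-5-en-3-yl]oxy}methyl)-4-methoxybenzene
Conditions: NaH, 4-methoxybenzyl chloride, Bu4NI (cat.), DMF, 0 °C to rt
Reagents that add atoms: 4-methoxybenzyl chloride, COc1ccc(CCl)cc1
Why: Williamson ether synthesis; the acetal is inert to base and C7 is untouched. A benzyl-type ether supports the polar 1,3-induction of step 5, survives LDA in step 6 and comes off oxidatively in step 7.

Step 3
Reactants: 5 1-({[(3R)-1,1-diethoxy-4,4-dimethylhex-5-en-3-yl]oxy}methyl)-4-methoxybenzene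
Product: 6 (3R)-3-[(4-methoxybenzyl)oxy]-4,4-dimethylhex-5-enal
Conditions: 1 M aq HCl, THF, 0 °C to rt
Reagents that add atoms: water, O
Why: Acid-catalysed acetal hydrolysis under conditions that leave the 4-methoxybenzyl ether and the alkene alone. The β-alkoxy aldehyde is used without delay to avoid β-elimination.

Step 4
Reactants: 7 3-methylcyclopent-2-en-1-one
Product: 9 1-methyl-3-(trimethylsilyloxy)cyclopenta-1,3-diene, via lithium dienolate 8 (not isolated)
Conditions: LDA, THF, −78 °C; Me3SiCl, −78 to 0 °C; cold aq NaHCO3/pentane, used at once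
Reagents that add atoms: chlorotrimethylsilane, C[Si](C)(C)Cl
Why: Kinetic deprotonation of a cyclic enone occurs at the α′ carbon (C10), and O-silylation of the cross-conjugated dienolate 8 fixes this regiochemistry. The diene is used at once because silyloxycyclopentadienes dimerise on standing.

Step 5
Reactants: 6 (3R)-3-[(4-methoxybenzyl)oxy]-4,4-dimethylhex-5-enal; 9 1-methyl-3-(trimethylsilyloxy)cyclopenta-1,3-diene
Product: 10 5-[(1R,3R)-1-hydroxy-3-(4-methoxybenzyloxy)-4,4-dimethylhex-5-en-1-yl]-3-methylcyclopent-2-en-1-one (both epimers at ring C5 = C10)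
Conditions: BF3·OEt2 (1 equiv), CH2Cl2, −78 °C; aq NaHCO3
Reagents that add atoms: none
Why: Mukaiyama aldol addition through an open transition state; with a non-chelating Lewis acid a β-alkoxy aldehyde reacts in the conformation that opposes the C=O and C–O dipoles, which leads to the 1,3-anti product, so C7 (R) sets C9 (R). C10 forms as a mixture, which does not matter because step 6 planarises it.

Step 6
Reactants: 10 5-[(1R,3R)-1-hydroxy-3-(4-methoxybenzyloxy)-4,4-dimethylhex-5-en-1-yl]-3-methylcyclopent-2-en-1-one
Product: 12 (5S)-5-[(1R,3R)-1-hydroxy-3-(4-methoxybenzyloxy)-4,4-dimethylhex-5-en-1-yl]-3,5-dimethylcyclopent-2-en-1-one, via dilithium enolate-alkoxide 11 (not isolated)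
Conditions: LDA (2.3 equiv), THF, −78 °C; MeI, DMPU, −78 to −40 °C; H2O
Reagents that add atoms: iodomethane, CI
Why: Fráter–Seebach-type alkylation: in the lithium-chelated 11 the C9 oxygen lies in the enolate plane, C8 covers one face and H the other, so iodomethane should enter anti to C8 and give the 9R,10S relation, with both C10 epimers of 10 converging on one product. Enolisation shuts off the retro-aldol path, and C-alkylation of the enolate is faster than O-alkylation of the hindered alkoxide.

Step 7
Reactants: 12 (5S)-5-[(1R,3R)-1-hydroxy-3-(4-methoxybenzyloxy)-4,4-dimethylhex-5-en-1-yl]-3,5-dimethylcyclopent-2-en-1-one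
Product: 13 (5S)-5-[(1R,3R)-1,3-dihydroxy-4,4-dimethylhex-5-en-1-yl]-3,5-dimethylcyclopent-2-en-1-one
Conditions: DDQ, CH2Cl2/pH 7 buffer (10:1), 0 °C
Reagents that add atoms: none
Why: Oxidative cleavage of a 4-methoxybenzyl ether by hydride abstraction and hydrolysis of the oxocarbenium ion. Enone, vinyl group and stereocentres are inert.

Step 8
Reactants: 13 (5S)-5-[(1R,3R)-1,3-dihydroxy-4,4-dimethylhex-5-en-1-yl]-3,5-dimethylcyclopent-2-en-1-one; 14 (E)-2-methylbut-2-enoyl chloride (tigloyl chloride)
Product: 15 (5S)-3,5-dimethyl-5-[(1R,3R)-4,4-dimethyl-1,3-bis(tigloyloxy)hex-5-en-1-yl]cyclopent-2-en-1-one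
Conditions: 14 (3 equiv), pyridine, DMAP (cat.), CH2Cl2, 0 to 40 °C
Reagents that add atoms: none
Why: DMAP-catalysed acylation of both neopentyl-type secondary alcohols; pyridine rather than a trialkylamine is used so that 14 is not deconjugated through its vinylketene, and its E geometry is carried into 15. With C10 quaternary the β-acyloxy ketone cannot eliminate, so the final esters serve as the only protecting groups from here on.

Step 9
Reactants: 15 (5S)-3,5-dimethyl-5-[(1R,3R)-4,4-dimethyl-1,3-bis(tigloyloxy)hex-5-en-1-yl]cyclopent-2-en-1-one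
Product: 16 (5S)-3,5-dimethyl-5-[(1R,3R,5E)-4,4-dimethyl-6-nitro-1,3-bis(tigloyloxy)hex-5-en-1-yl]cyclopent-2-en-1-one
Conditions: AgNO2 (3 equiv), TEMPO (0.4 equiv), 4 Å MS, ClCH2CH2Cl, 70 °C
Reagents that add atoms: silver nitrite, [Ag+].[O-]N=O
Why: Radical nitration–dehydrogenation of a terminal alkene: NO2 released from AgNO2 adds to the unhindered terminus C11, and TEMPO removes a hydrogen atom from the adduct radical to give the E-nitroalkene. The electrophilic radical should prefer the only electron-rich, monosubstituted alkene over the enone and the two trisubstituted enoates.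

Step 10
Reactants: 16 (5S)-3,5-dimethyl-5-[(1R,3R,5E)-4,4-dimethyl-6-nitro-1,3-bis(tigloyloxy)hex-5-en-1-yl]cyclopent-2-en-1-one
Product: 18 (1R,4R,5R,7R,9R,10S,11R)-11-nitro-1-(triethylsilyloxy)-10(11→1)abeo-longipin-2-ene-7,9-diyl ditiglate (bicyclo[2.2.1]hept-2-ene C1–C2=C3–C4–C5–C11 bridged by C10; nitro endo), via triethylsilyloxy-cyclopentadiene 17 (not isolated)
Conditions: Et3SiOTf (1.5 equiv), Et3N (3 equiv), CH2Cl2 (0.005 M), 0 °C, then 40 °C
Reagents that add atoms: triethylsilyl trifluoromethanesulfonate, CC[Si](CC)(CC)OS(=O)(=O)C(F)(F)F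
Why: Soft enolisation of 16 can only go to the γ side because C10 is quaternary; of the two possible dienol ethers only the endocyclic cyclopentadiene 17 is s-cis, and since they interconvert through Et3NH+ the cycloaddition drains the mixture. 17 then undergoes a normal-electron-demand intramolecular Diels–Alder reaction, the closest known types being silyloxydiene plus nitroalkene and cyclopentadienes tethered through a fully substituted sp3 carbon, which cannot suffer 1,5-hydrogen shifts. Two rings close: the cyclohexene C1–C2=C3–C4–C5–C11 through the [4+2] bond pair C4–C5/C1–C11, which turns the cyclopentadiene into a bicyclo[2.2.1]heptene, and the cycloheptane C4–C5–C6–C7–C8–C9–C10 as the tether ring. The selectivity needed is regiochemical: the 1-silyloxy and 3-methyl groups both raise the HOMO coefficient at C4, the LUMO of the nitroalkene is largest at C5, and the neopentyl C5 avoids the fully substituted C1, so electronics and sterics agree on C4–C5 and C1–C11. The tether reaches only the diene face over which it hangs, so C1 and C4 follow from C10, and for the same reason C6 must stand exo on C5. Suprafacial addition to the E alkene then puts the nitro group endo on C11, trans to C6, which is also the more stable position if C11 should epimerise. The tiglates are trisubstituted and far less electrophilic dienophiles, and high dilution suppresses dimerisation of 17.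

Step 11
Reactants: 18 (1R,4R,5R,7R,9R,10S,11R)-11-nitro-1-(triethylsilyloxy)-10(11→1)abeo-longipin-2-ene-7,9-diyl ditiglate
Product: 19 (1R,4R,5R,7R,9R,10S,11R)-11-amino-1-(triethylsilyloxy)-10(11→1)abeo-longipin-2-ene-7,9-diyl ditiglate (amine endo)
Conditions: Zn dust, AcOH/THF (1:2), 0 °C to rt; aq NaHCO3
Reagents that add atoms: none
Why: Dissolving-metal reduction of a secondary nitroalkane to the primary amine, a reaction that normally keeps the configuration at carbon; enoates, the trisubstituted alkene and the hindered silyl ether tolerate zinc in dilute acetic acid. β-Elimination of the silyloxy group is impossible because it would give a bridgehead alkene.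

Step 12
Reactants: 19 (1R,4R,5R,7R,9R,10S,11R)-11-amino-1-(triethylsilyloxy)-10(11→1)abeo-longipin-2-ene-7,9-diyl ditiglate
Product: 21 (4R,5S,7R,9R,10R,11R)-1-oxolongipin-2-ene-7,9-diyl ditiglate (target), via endo-diazonium acetate 20 (not isolated)
Conditions: t-BuONO (1.5 equiv), AcOH (3 equiv), CH2Cl2, 0 °C to rt
Reagents that add atoms: none
Why: Proposed new method: nitrosation gives the endo-diazonium ion 20, whose C11–N bond is antiperiplanar only to C1–C10 (C1–C2 and C1–O are gauche), so with the silyloxy lone pair pushing, C10 should migrate from C1 to C11 with inversion at C11 and retention at C10 as N2 leaves. This contracts the five-membered ring C1–C10–C4–C5–C11 to the cyclobutane and, after loss of the silyl group to acetate, unveils the conjugated C1 ketone. The closest known reaction types are the Tiffeneau–Demjanov (semipinacol) deamination of rigid cyclic 1,2-amino alcohols, in which the anti ring bond migrates and the ring contracts, the pinacol-type shift of bridgehead-oxygenated bicyclo[2.2.2]octene Diels–Alder adducts to bicyclo[3.2.1]octenones, and the semibenzilic five-to-four contraction of cage α-halo ketones; the bicyclo[2.2.1] to bicyclo[3.1.1] version is the new element.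

## Compound list

1 | 3,3-diethoxypropan-1-ol | CCOC(CCO)OCC | starting material
2 | 3-methylbuta-1,2-diene | CC(C)=C=C | starting material
3 | 3,3-diethoxypropanal | CCOC(CC=O)OCC | intermediate
4 | (3R)-1,1-diethoxy-4,4-dimethylhex-5-en-3-ol | CCOC(C[C@@H](O)C(C)(C)C=C)OCC | intermediate
5 | 1-({[(3R)-1,1-diethoxy-4,4-dimethylhex-5-en-3-yl]oxy}methyl)-4-methoxybenzene | CCOC(C[C@@H](OCc1ccc(OC)cc1)C(C)(C)C=C)OCC | intermediate
6 | (3R)-3-[(4-methoxybenzyl)oxy]-4,4-dimethylhex-5-enal | O=CC[C@@H](OCc1ccc(OC)cc1)C(C)(C)C=C | intermediate
7 | 3-methylcyclopent-2-en-1-one | CC1=CC(=O)CC1 | starting material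
8 | lithium cross-conjugated dienolate of 7 (C1–O, C1=C10, C2=C3) | [Li+].[O-]C1=CCC(C)=C1 | intermediate
9 | 1-methyl-3-(trimethylsilyloxy)cyclopenta-1,3-diene | C[Si](C)(C)OC1=CCC(C)=C1 | intermediate
10 | 5-[(1R,3R)-1-hydroxy-3-(4-methoxybenzyloxy)-4,4-dimethylhex-5-en-1-yl]-3-methylcyclopent-2-en-1-one, both C10 epimers | O=C1C=C(C)CC1[C@H](O)C[C@@H](OCc2ccc(OC)cc2)C(C)(C)C=C | intermediate
11 | dilithium enolate-alkoxide of 10 | [Li+].[Li+].[O-]C1=C(CC(C)=C1)[C@H]([O-])C[C@@H](OCc2ccc(OC)cc2)C(C)(C)C=C | intermediate
12 | (5S)-5-[(1R,3R)-1-hydroxy-3-(4-methoxybenzyloxy)-4,4-dimethylhex-5-en-1-yl]-3,5-dimethylcyclopent-2-en-1-one | O=C1C=C(C)C[C@@]1(C)[C@H](O)C[C@@H](OCc2ccc(OC)cc2)C(C)(C)C=C | intermediate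
13 | (5S)-5-[(1R,3R)-1,3-dihydroxy-4,4-dimethylhex-5-en-1-yl]-3,5-dimethylcyclopent-2-en-1-one | O=C1C=C(C)C[C@@]1(C)[C@H](O)C[C@@H](O)C(C)(C)C=C | intermediate
14 | (E)-2-methylbut-2-enoyl chloride | C/C=C(\C)C(=O)Cl | starting material
15 | (5S)-3,5-dimethyl-5-[(1R,3R)-4,4-dimethyl-1,3-bis(tigloyloxy)hex-5-en-1-yl]cyclopent-2-en-1-one | O=C1C=C(C)C[C@@]1(C)[C@H](OC(=O)/C(C)=C/C)C[C@@H](OC(=O)/C(C)=C/C)C(C)(C)C=C | intermediate
16 | (5S)-3,5-dimethyl-5-[(1R,3R,5E)-4,4-dimethyl-6-nitro-1,3-bis(tigloyloxy)hex-5-en-1-yl]cyclopent-2-en-1-one | O=C1C=C(C)C[C@@]1(C)[C@H](OC(=O)/C(C)=C/C)C[C@@H](OC(=O)/C(C)=C/C)C(C)(C)/C=C/[N+](=O)[O-] | intermediate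
17 | (5S)-1-(triethylsilyloxy)-3,5-dimethyl-5-[(1R,3R,5E)-4,4-dimethyl-6-nitro-1,3-bis(tigloyloxy)hex-5-en-1-yl]cyclopenta-1,3-diene | CC[Si](CC)(CC)OC1=CC(C)=C[C@@]1(C)[C@H](OC(=O)/C(C)=C/C)C[C@@H](OC(=O)/C(C)=C/C)C(C)(C)/C=C/[N+](=O)[O-] | intermediate
18 | (1R,4R,5R,7R,9R,10S,11R)-11-endo-nitro-1-(triethylsilyloxy)-10(11→1)abeo-longipin-2-ene-7,9-diyl ditiglate | C/C=C(\C)C(=O)O[C@@H]1C[C@@H](OC(=O)/C(C)=C/C)[C@@]2(C)[C@]3(O[Si](CC)(CC)CC)C=C(C)[C@H]2[C@@H]([C@H]3[N+](=O)[O-])C1(C)C | intermediate
19 | (1R,4R,5R,7R,9R,10S,11R)-11-endo-amino-1-(triethylsilyloxy)-10(11→1)abeo-longipin-2-ene-7,9-diyl ditiglate | C/C=C(\C)C(=O)O[C@@H]1C[C@@H](OC(=O)/C(C)=C/C)[C@@]2(C)[C@]3(O[Si](CC)(CC)CC)C=C(C)[C@H]2[C@@H]([C@H]3N)C1(C)C | intermediate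
20 | 11-endo-diazonium acetate derived from 19 | C/C=C(\C)C(=O)O[C@@H]1C[C@@H](OC(=O)/C(C)=C/C)[C@@]2(C)[C@]3(O[Si](CC)(CC)CC)C=C(C)[C@H]2[C@@H]([C@H]3[N+]#N)C1(C)C.CC(=O)[O-] | intermediate
21 | (4R,5S,7R,9R,10R,11R)-1-oxolongipin-2-ene-7,9-diyl ditiglate | C/C=C(\C)C(=O)O[C@@H]1C[C@@H](OC(=O)/C(C)=C/C)[C@@]2(C)[C@@H]3C(=O)C=C(C)[C@H]2[C@@H]3C1(C)C | target

## Step count and least certain steps

Total step count: 12. Longest linear sequence: 11 (steps 1–3 and 5–12; step 4 is a one-step branch).

**Step 12 (Proposed new method).**
- What may go wrong: dinitrogen may leave ahead of the migration. The electron-deficient C11 would then be captured by the C2=C3 π bond or by the C1–C2 bond (net vinyl shift to a less strained skeleton), by a hydride from C5, or by acetate. All of these avoid the strain that the C10 shift has to build up.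
- Fallback, from 15 back to 21: the nitrogen leaving group is replaced by a sulfonate that cannot ionise by itself.
  - Cross-metathesis of 15 with pinacol vinylboronate (second-generation Hoveyda–Grubbs catalyst, CH2Cl2, 40 °C) should give the (E)-alkenylboronate F1.
  - Silylation as in step 10 and heating (toluene, 130 °C) should give the endo-boryl norbornene F2.
  - NaBO3 oxidation, which retains configuration, gives the endo-alcohol F3. MsCl/Et3N then gives the endo-mesylate F4.
  - Bu4NF frees the C1 alkoxide. It can expel the mesylate only through the backside shift of the anti bond C1–C10, giving 21.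
  - This last step is the base-induced pinacol-type rearrangement of a vicinal hydroxy sulfonate, a standard, stereoelectronically strict ring contraction. Its five-to-four variant is known from the semibenzilic contraction of cage ketones.

**Step 10 (key step).**
- What may go wrong: the leading bond C4–C5 joins two carbons that each have a quaternary neighbour, and the tether ring has seven members. The cycloaddition may therefore be slower than dimerisation or desilylation of the diene, or the process may stop after the first bond.
- Fallback, from 16 back to 18: the two bonds are made one after the other.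
  - 16 is silylated to 17 at −78 °C and SnCl4 is added, so that C4 adds to C5 in a Mukaiyama–Michael reaction. Aqueous work-up should give the bicyclic nitro enone F5.
  - Catalytic DBU closes C11–C1 by an intramolecular Henry reaction to the nitro alcohol F6. This step is reversible, and the nitro group settles endo, trans to C6.
  - Et3SiOTf/2,6-lutidine traps F6 as 18.

**Step 6.**
- What may go wrong: retro-aldol cleavage may occur at the mono-alkoxide stage. Facial selectivity may be lost if the lithium chelate is broken by the cosolvent. O-methylation is also possible.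
- Fallback, from 6 and 7 back to 12: the methyl group is placed before the aldol, so that the quaternary centre forms in the C–C coupling itself.
  - 7 is methylated (LDA, MeI) to 3,5-dimethylcyclopent-2-en-1-one F7.
  - F7 is converted (LDA, Me3SiCl) into the tetrasubstituted silyl dienol ether F8.
  - F8 is added to 6 under TiCl4 chelation of the aldehyde and its ether oxygen.
  - The C10 epimers are separated, and the unwanted one can be returned to 6 and F7 by retro-aldol cleavage.

**Step 9.**
- What may go wrong: conversion of the neopentyl vinyl group may be sluggish, and NO2 may attack the enone or the tiglate alkenes.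
- Fallback, from 15 back to 16: C11 is exchanged instead of functionalised.
  - Ozonolysis of the only electron-rich alkene (O3, CH2Cl2, −78 °C, dye end point; Me2S) should give the aldehyde F9.
  - A Henry reaction with nitromethane gives the nitro alcohol F10.
  - MsCl/Et3N dehydrates F10 to the E-nitroalkene 16.

## Further compounds

F1 | step 12 | (5S)-3,5-dimethyl-5-[(1R,3R,5E)-4,4-dimethyl-6-(pinacolatoboryl)-1,3-bis(tigloyloxy)hex-5-en-1-yl]cyclopent-2-en-1-one | O=C1C=C(C)C[C@@]1(C)[C@H](OC(=O)/C(C)=C/C)C[C@@H](OC(=O)/C(C)=C/C)C(C)(C)/C=C/B2OC(C)(C)C(C)(C)O2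
F2 | step 12 | 11-endo-(pinacolatoboryl)-1-(triethylsilyloxy)-10(11→1)abeo-longipin-2-ene-7,9-diyl ditiglate | C/C=C(\C)C(=O)O[C@@H]1C[C@@H](OC(=O)/C(C)=C/C)[C@@]2(C)[C@]3(O[Si](CC)(CC)CC)C=C(C)[C@H]2[C@@H]([C@H]3B4OC(C)(C)C(C)(C)O4)C1(C)C
F3 | step 12 | 11-endo-hydroxy-1-(triethylsilyloxy)-10(11→1)abeo-longipin-2-ene-7,9-diyl ditiglate | C/C=C(\C)C(=O)O[C@@H]1C[C@@H](OC(=O)/C(C)=C/C)[C@@]2(C)[C@]3(O[Si](CC)(CC)CC)C=C(C)[C@H]2[C@@H]([C@H]3O)C1(C)C
F4 | step 12 | 11-endo-(methanesulfonyloxy)-1-(triethylsilyloxy)-10(11→1)abeo-longipin-2-ene-7,9-diyl ditiglate | C/C=C(\C)C(=O)O[C@@H]1C[C@@H](OC(=O)/C(C)=C/C)[C@@]2(C)[C@]3(O[Si](CC)(CC)CC)C=C(C)[C@H]2[C@@H]([C@H]3OS(C)(=O)=O)C1(C)C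
F5 | step 10 | bicyclic nitro enone (cyclopentenone C1–C4, C10 fused at C4–C10 to the cycloheptane; C5 bears CH2NO2) | C/C=C(\C)C(=O)O[C@@H]1C[C@@H](OC(=O)/C(C)=C/C)[C@@]2(C)C(=O)C=C(C)[C@H]2[C@@H](C[N+](=O)[O-])C1(C)C
F6 | step 10 | 1-hydroxy-11-endo-nitro-10(11→1)abeo-longipin-2-ene-7,9-diyl ditiglate | C/C=C(\C)C(=O)O[C@@H]1C[C@@H](OC(=O)/C(C)=C/C)[C@@]2(C)[C@]3(O)C=C(C)[C@H]2[C@@H]([C@H]3[N+](=O)[O-])C1(C)C
F7 | step 6 | 3,5-dimethylcyclopent-2-en-1-one (racemic) | CC1CC(C)=CC1=O
F8 | step 6 | 1,4-dimethyl-2-(trimethylsilyloxy)cyclopenta-1,3-diene | C[Si](C)(C)OC1=C(C)CC(C)=C1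
F9 | step 9 | (3R,5R)-5-[(1S)-1,4-dimethyl-2-oxocyclopent-3-en-1-yl]-2,2-dimethyl-3,5-bis(tigloyloxy)pentanal | O=C1C=C(C)C[C@@]1(C)[C@H](OC(=O)/C(C)=C/C)C[C@@H](OC(=O)/C(C)=C/C)C(C)(C)C=O
F10 | step 9 | Henry adduct of F9 (both carbinol epimers) | O=C1C=C(C)C[C@@]1(C)[C@H](OC(=O)/C(C)=C/C)C[C@@H](OC(=O)/C(C)=C/C)C(C)(C)C(O)C[N+](=O)[O-]
A1 | alternative 1 | bicyclo[5.4.0]undecenone C5-mesylate with C7 and C9 tert-butyldimethylsilyl ethers | CC(C)(C)[Si](C)(C)O[C@@H]1C[C@@H](O[Si](C)(C)C(C)(C)C)[C@@]2(C)CC(=O)C=C(C)[C@H]2[C@H](OS(C)(=O)=O)C1(C)C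
A2 | alternative 2 | (2E,6E,8R)-8-(tert-butyldimethylsilyloxy)-3,7,11-trimethyl-10-oxododeca-2,6-dienoic acid | OC(=O)/C=C(\C)CC/C=C(\C)[C@H](O[Si](C)(C)C(C)(C)C)CC(=O)C(C)C
A3 | alternative 2 | 2-methylenebicyclo[3.1.1]heptan-6-one bearing at C7 a methyl group and the (1R)-1-silyloxy-4-methyl-3-oxopentyl chain | C=C1CC[C@@H]2C(=O)[C@H]1[C@@]2(C)[C@H](O[Si](C)(C)C(C)(C)C)CC(=O)C(C)C
A4 | alternative 3 | (1R,5R)-(+)-verbenone | CC1(C)[C@@H]2C(=O)C=C(C)[C@H]1C2
A5 | alternative 3 | verbenone analogue with the C10 methyl group anti to the enone bridge oxidised to CHO | O=C[C@@]1(C)[C@@H]2C(=O)C=C(C)[C@H]1C2
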